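## Retrosynthetic overview

1. Clerodane numbering is used: ring A = cyclohexene C1–C5/C10, ring B = cyclohexane C5–C10, ring C = seven-membered ketone (C1, C10, C9, C11, C12, C13, C16), ring D = furan, ring E = 18,19-lactone. Enabling feature: in ring A the C3=C4 double bond is flanked by C2–OH and by quaternary C5 bearing C19H2–O, both on the α face, and H-1/H-10 are trans. This is the retron of a 2-pyrone [4+2] adduct (C19(=O)–O–C2 bridge across ring A) with an E-alkene.
2. Ring C is opened last at C12–C13 (Friedel–Crafts acylation of the furan β-carbon by the C12 acid). Ring E and the 7α-acetate come from hydride opening of the bridge (C19H2OH, C2–OH), relactonisation onto C18, and reduction of a C7 ketone.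
3. Key disconnection: C5–C10 together with C1–C2, by an intramolecular Diels–Alder reaction of a 3-tethered tert-butyl 2-pyrone-4-carboxylate with an (E)-2-alkenylfuran. It closes rings B and A and sets C5, C10, C1 and C2.
4. The cycloaddition substrate is cut at C6–C7 (Pd-catalysed acylation of a pyranonylmethylzinc reagent). The acid partner, with the C8/C9 stereodiad, comes from an Ireland–Claisen rearrangement of a furyl allylic acetate built from methyl (R)-3-hydroxy-2-methylpropanoate and furfural.
5. Ring order: D (bought) → temporary pyrone → B and A (key step) → E → C.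

Key step: step 17

Remark (assumption): in step 3 the (S,S)-ProPhenol ligand is taken to deliver the (S)-carbinol; if the sense proves opposite, its enantiomer is used and nothing else changes.

## Route

Step 1
Reactants: 1 methyl (R)-3-hydroxy-2-methylpropanoate
Product: 2 methyl (R)-3-[(tert-butyldimethylsilyl)oxy]-2-methylpropanoate
Conditions: TBSCl, imidazole, CH2Cl2, 0 °C to rt
Reagents that add atoms: tert-butyldimethylsilyl chloride, CC(C)(C)[Si](C)(C)Cl
Why: Routine silylation of a primary alcohol; the bought stereocentre (later C8) is not touched.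

Step 2
Reactants: 2
Product: 4 (S)-tert-butyldimethyl[(2-methylbut-3-yn-1-yl)oxy]silane, via aldehyde 3 (not isolated)
Conditions: i-Bu2AlH, CH2Cl2, −78 °C; then MeOH, K2CO3, dimethyl (1-diazo-2-oxopropyl)phosphonate, −78 °C to rt
Reagents that add atoms: dimethyl (1-diazo-2-oxopropyl)phosphonate, COP(=O)(OC)C(=[N+]=[N-])C(C)=O
Why: Partial ester reduction followed in the same flask by Seyferth–Gilbert homologation, so the epimerisable α-methyl aldehyde is never isolated.

Step 3
Reactants: 4; 5 furan-2-carbaldehyde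
Product: 7 (1S,4S)-5-[(tert-butyldimethylsilyl)oxy]-1-(furan-2-yl)-4-methylpent-2-yn-1-ol, via alkynylzinc 6 (not isolated)
Conditions: (S,S)-ProPhenol (10 mol %), Me2Zn, Ph3P=O (20 mol %), PhMe, 0 to 4 °C
Reagents that add atoms: none
Why: Catalytic enantioselective zinc alkynylation of an aromatic aldehyde; the ligand, not the remote methyl centre, should set the (S)-carbinol that is later relayed to C9.

Step 4
Reactants: 7
Product: 9 (1S,2Z,4R)-5-[(tert-butyldimethylsilyl)oxy]-1-(furan-2-yl)-3-iodo-4-methylpent-2-en-1-ol, via cyclic alkenylalanate 8 (not isolated)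
Conditions: NaAlH2(OCH2CH2OMe)2, THF, 0 °C to rt; then I2, −78 to 0 °C
Reagents that add atoms: iodine, II
Why: Alkoxide-directed trans-hydroalumination of the propargylic alcohol puts aluminium on the distal carbon in a five-membered aluminate, and iodinolysis with retention should give the (Z)-3-iodo allylic alcohol.

Step 5
Reactants: 9
Product: 10 (1S,2E,4S)-5-[(tert-butyldimethylsilyl)oxy]-1-(furan-2-yl)-3,4-dimethylpent-2-en-1-ol
Conditions: MeZnCl, Pd(PPh3)4 (5 mol %), THF, 0 °C to rt
Reagents that add atoms: methylzinc chloride, C[Zn]Cl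
Why: Negishi coupling with retention of alkene geometry should give the trisubstituted E-alkene with the new methyl (later C20) cis to the carbinol carbon.

Step 6
Reactants: 10
Product: 11 (1S,2E,4S)-5-[(tert-butyldimethylsilyl)oxy]-1-(furan-2-yl)-3,4-dimethylpent-2-en-1-yl acetate
Conditions: Ac2O, Et3N, DMAP (cat.), CH2Cl2, 0 °C
Reagents that add atoms: acetic anhydride, CC(=O)OC(C)=O
Why: Acetylation under basic, non-ionising conditions spares the furfuryl/allylic C–O bond; the acetyl carbons become C11 and C12.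

Step 7
Reactants: 11
Product: 14 (3R,4E)-3-{(2S)-1-[(tert-butyldimethylsilyl)oxy]propan-2-yl}-5-(furan-2-yl)-3-methylpent-4-enoic acid, via silyl ketene acetal 12 (not isolated), via trimethylsilyl ester 13 (not isolated)
Conditions: LiN(i-Pr)2, TMSCl, THF, −78 °C; then rt to 60 °C; then aq. NH4Cl
Reagents that add atoms: none
Why: Ireland–Claisen rearrangement through a chair transition state with the furyl group equatorial (its axial placement would clash with the cis methyl) should transfer the (S)-carbinol configuration to the new quaternary centre (C9, R) and give the E-alkene C10=C1.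

Step 8
Reactants: 14
Product: 15 tert-butyl (3R,4E)-3-{(2S)-1-[(tert-butyldimethylsilyl)oxy]propan-2-yl}-5-(furan-2-yl)-3-methylpent-4-enoate
Conditions: Boc2O, DMAP (cat.), t-BuOH, rt
Reagents that add atoms: di-tert-butyl dicarbonate, CC(C)(C)OC(=O)OC(=O)OC(C)(C)C; tert-butanol, CC(C)(C)O
Why: DMAP-catalysed tert-butyl esterification via the mixed carbonic anhydride is neutral enough for the alkenylfuran and the silyl ether.

Step 9
Reactants: 15
Product: 16 tert-butyl (3R,4E)-5-(furan-2-yl)-3-[(2S)-1-hydroxypropan-2-yl]-3-methylpent-4-enoate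
Conditions: Bu4NF, AcOH, THF, 0 °C to rt
Reagents that add atoms: none
Why: Fluoride desilylation; the acetic acid buffer should keep the alkoxide from attacking the tert-butyl ester.

Step 10
Reactants: 16
Product: 18 (2S,3R,4E)-3-(2-tert-butoxy-2-oxoethyl)-5-(furan-2-yl)-2,3-dimethylpent-4-enoic acid, via aldehyde 17 (not isolated)
Conditions: TEMPO (cat.), PhI(OAc)2, MeCN/H2O (pH 7 buffer), rt
Reagents that add atoms: water, O
Why: Oxoammonium oxidation of the primary alcohol to the acid through the aldehyde hydrate, under near-neutral conditions that should preserve the α-stereocentre (C8) and the furan.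

Step 11
Reactants: 19 ethyl propanoate; 20 di-tert-butyl oxalate
Product: 22 1-tert-butyl 4-ethyl 3-methyl-2-oxobutanedioate, via lithium enolate 21 (not isolated)
Conditions: LiN(i-Pr)2, THF, −78 °C; then 20, −78 to 0 °C; then aq. HCl
Reagents that add atoms: none
Why: Crossed Claisen condensation of an ester enolate with a non-enolisable oxalate; it supplies C6, C5, C19 (from the propanoate) and C4, C18 (from the oxalate).

Step 12
Reactants: 22
Product: 23 1-tert-butyl 4-ethyl (2Z)-3-methyl-2-{[(trifluoromethyl)sulfonyl]oxy}but-2-enedioate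
Conditions: Tf2O, aq. LiOH, PhMe, 5 °C
Reagents that add atoms: trifluoromethanesulfonic anhydride, O=S(=O)(OS(=O)(=O)C(F)(F)F)C(F)(F)F
Why: O-Triflation of the lithium-chelated enolate should give the Z enol triflate (triflate cis to the ethyl ester), the geometry needed for the later ring closure.

Step 13
Reactants: 23; 24 (E)-2-(2-ethoxyethenyl)-4,4,5,5-tetramethyl-1,3,2-dioxaborolane
Product: 25 1-tert-butyl 4-ethyl (2E)-2-[(E)-2-ethoxyethenyl]-3-methylbut-2-enedioate
Conditions: Pd(dppf)Cl2 (5 mol %), K3PO4, dioxane/H2O, 60 °C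
Reagents that add atoms: none
Why: Suzuki–Miyaura coupling of an electron-poor vinyl triflate with retention at both partners; it attaches C3 and C2 cis to the ethyl ester.

Step 14
Reactants: 25
Product: 27 tert-butyl 3-methyl-2-oxo-2H-pyran-4-carboxylate, via aldehyde 26 (not isolated)
Conditions: PPTS (cat.), acetone/H2O, 45 °C; then DBU (cat.), PhMe, rt
Reagents that add atoms: water, O
Why: Enol-ether hydrolysis followed by enol lactonisation onto the cis ethyl ester with loss of ethanol (the 2-pyranone/isocoumarin annulation of alkoxyvinyl esters); the acid is mild enough for the tert-butyl ester.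

Step 15
Reactants: 27
Product: 28 tert-butyl 3-(bromomethyl)-2-oxo-2H-pyran-4-carboxylate
Conditions: NBS, AIBN (cat.), PhCF3, 85 °C
Reagents that add atoms: N-bromosuccinimide, O=C1CCC(=O)N1Br
Why: Wohl–Ziegler bromination of the only allylic (benzylic-type) methyl group of the ester-deactivated pyrone.

Step 16
Reactants: 18; 28
Product: 31 tert-butyl 3-[(3S,4R,5E)-4-(2-tert-butoxy-2-oxoethyl)-6-(furan-2-yl)-3,4-dimethyl-2-oxohex-5-en-1-yl]-2-oxo-2H-pyran-4-carboxylate, via acid chloride 29 (not isolated), via pyranonylmethylzinc bromide 30 (not isolated)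
Conditions: 18, 1-chloro-N,N,2-trimethylprop-1-en-1-amine, CH2Cl2, 0 °C; 28, Zn dust, LiCl, THF, 0 °C; then combine, Pd(PPh3)4 (5 mol %), THF, 0 °C to rt
Reagents that add atoms: none
Why: Negishi acylation of a benzylic-type organozinc by an acid chloride forms the C6–C7 bond at the exocyclic carbon (as with benzylzinc halides) and leaves the pyrone intact; base-free conditions protect the α-stereocentre C8.

Step 17
Reactants: 31
Product: 32 bridged-lactone cycloadduct (C19(=O)–O–C2 bridge on the α face; C3=C4; 4-CO2t-Bu; 7-oxo; 1β-furan-2-yl; 10β-H; 8α-Me; 9α-Me; 9β-CH2CO2t-Bu)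
Conditions: PhMe (0.01 M), BHT (cat.), 100 °C
Reagents that add atoms: none
Why: Thermal intramolecular inverse-electron-demand Diels–Alder reaction in which the ester-activated 2-pyrone (diene C5=C4–C3=C2) adds suprafacially to the electron-rich E-alkenylfuran (C10=C1), forming C5–C10 and C1–C2 in one event with the CO2 bridge retained; the closest known reaction type is the intramolecular [4+2] cycloaddition of 3-tethered 2-pyrones with alkenes to 2-oxabicyclo[2.2.2]octenones. Ring B closes through C5–C10 as the six-membered tether ring of a type 1 (fused-mode) intramolecular Diels–Alder reaction, and ring A closes by the cycloaddition itself (C5–C10 plus C1–C2), with the lactone bridge spanning its α face. C5 and C2 are set by the bridge, which forces C19 and the C2 oxygen cis; C10 and C1 are set by the E-alkene (trans H-10/H-1) and by the endo furyl group with the tether exo, which gives the trans A/B fusion (C19 α, H-10 β). The absolute sense of all four centres is controlled by C8 and C9 through a chair-like tether with the C8 methyl equatorial, the C9 methyl axial and the bulkier CH2CO2t-Bu equatorial, the sp2 C7 ketone adding no further axial group. The step needs endo/exo and π-facial selectivity and retention of alkene geometry: regiochemistry is fixed by the four-atom tether and is electronically matched (nucleophilic C10 onto C5, the β-carbon of the C4 ester; furfuryl-stabilised C1 onto C2), and the non-polar medium should keep the addition concerted. The temperature stays below that at which such adducts extrude CO2.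

Step 18
Reactants: 32
Product: 33 cycloadduct diacid (as 32 with 4-CO2H and 9β-CH2CO2H)
Conditions: TFA/CH2Cl2 (1:4), anisole, 0 °C to rt
Reagents that add atoms: none
Why: Acidolysis of both tert-butyl esters, with anisole trapping the tert-butyl cation away from the furan; the bridged lactone should survive because ionisation at C2 is disfavoured by the conjugated carboxyl.

Step 19
Reactants: 33
Product: 36 2α;7α-dihydroxy 18,19-olide acid (C3=C4; 1β-furan-2-yl; 9β-CH2CO2H), via dilithium dicarboxylate 34 (not isolated), via trihydroxy diacid 35 (not isolated)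
Conditions: LiOt-Bu (2.0 equiv), THF, 0 °C; then LiBH4, 0 °C to rt; then 1 M HCl, rt
Reagents that add atoms: none
Why: The carboxylates are inert to LiBH4, which reduces the strained bridging lactone to C19H2OH/C2–OH and the C7 ketone from the β face (the α face is blocked by the syn-axial C19 bridge carbon and C20 methyl), setting 7α-OH; acidification should lactonise C19–OH onto the C18 acid to the five-membered ring E.

Step 20
Reactants: 36
Product: 38 2α-(tert-butyldimethylsilyloxy)-7α-hydroxy 18,19-olide acid, via bis-silyl derivative 37 (not isolated)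
Conditions: TBSCl, imidazole, DMF, 0 °C to rt; then K2CO3 (cat.), MeOH/H2O, 0 °C
Reagents that add atoms: tert-butyldimethylsilyl chloride, CC(C)(C)[Si](C)(C)Cl
Why: The equatorial allylic C2–OH is silylated while the axial 7α-OH, flanked by two syn-axial carbons, should stay free; the labile silyl ester is cleaved in the mild methanolysis.

Step 21
Reactants: 38
Product: 40 7α-acetoxy-2α-(tert-butyldimethylsilyloxy) 18,19-olide acid, via mixed anhydride 39 (not isolated)
Conditions: Ac2O, DMAP, Et3N, CH2Cl2, rt to 40 °C; then aq. NaHCO3/THF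
Reagents that add atoms: acetic anhydride, CC(=O)OC(C)=O
Why: DMAP-catalysed acetylation of the hindered axial alcohol; the mixed anhydride formed at the carboxyl group is hydrolysed in the work-up.

Step 22
Reactants: 40
Product: 42 2-O-tert-butyldimethylsilyl ether of the target, via acid chloride 41 (not isolated)
Conditions: 1-chloro-N,N,2-trimethylprop-1-en-1-amine, CH2Cl2, 0 °C; then SnCl4, −78 to −30 °C
Reagents that add atoms: none
Why: Intramolecular Friedel–Crafts acylation at the furan β-carbon C13 closes the seven-membered ring C; the peri relationship of the equatorial 9β-CH2COCl and 1β-furyl groups favours closure, and the more nucleophilic α-carbon cannot be reached intramolecularly.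

Step 23
Reactants: 42
Product: 43 target CNP0182929.1
Conditions: HF·pyridine, THF, 0 °C to rt
Reagents that add atoms: none
Why: Fluoride cleavage of the secondary silyl ether under mildly acidic conditions that should leave the acetate, the butenolide and the furyl ketone untouched.

## Compound list

1 | methyl (R)-3-hydroxy-2-methylpropanoate | COC(=O)[C@H](C)CO | starting material
2 | methyl (R)-3-[(tert-butyldimethylsilyl)oxy]-2-methylpropanoate | COC(=O)[C@H](C)CO[Si](C)(C)C(C)(C)C | intermediate
3 | (R)-3-[(tert-butyldimethylsilyl)oxy]-2-methylpropanal | O=C[C@H](C)CO[Si](C)(C)C(C)(C)C | intermediate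
4 | (S)-tert-butyldimethyl[(2-methylbut-3-yn-1-yl)oxy]silane | C#C[C@H](C)CO[Si](C)(C)C(C)(C)C | intermediate
5 | furan-2-carbaldehyde | O=Cc1ccco1 | starting material
6 | {(3S)-4-[(tert-butyldimethylsilyl)oxy]-3-methylbut-1-yn-1-yl}(methyl)zinc | C[Zn]C#C[C@H](C)CO[Si](C)(C)C(C)(C)C | intermediate
7 | (1S,4S)-5-[(tert-butyldimethylsilyl)oxy]-1-(furan-2-yl)-4-methylpent-2-yn-1-ol | O[C@H](c1ccco1)C#C[C@H](C)CO[Si](C)(C)C(C)(C)C | intermediate
8 | sodium cyclic alkenyl(alkoxy)bis(2-methoxyethoxy)aluminate from 7 (Al on the distal alkene carbon, five-membered O–Al ring) | [Na+].COCCO[Al-]1(OCCOC)O[C@H](c2ccco2)C=C1[C@H](C)CO[Si](C)(C)C(C)(C)C | intermediate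
9 | (1S,2Z,4R)-5-[(tert-butyldimethylsilyl)oxy]-1-(furan-2-yl)-3-iodo-4-methylpent-2-en-1-ol | O[C@H](c1ccco1)/C=C(\I)[C@H](C)CO[Si](C)(C)C(C)(C)C | intermediate
10 | (1S,2E,4S)-5-[(tert-butyldimethylsilyl)oxy]-1-(furan-2-yl)-3,4-dimethylpent-2-en-1-ol | O[C@H](c1ccco1)/C=C(\C)[C@H](C)CO[Si](C)(C)C(C)(C)C | intermediate
11 | (1S,2E,4S)-5-[(tert-butyldimethylsilyl)oxy]-1-(furan-2-yl)-3,4-dimethylpent-2-en-1-yl acetate | CC(=O)O[C@H](c1ccco1)/C=C(\C)[C@H](C)CO[Si](C)(C)C(C)(C)C | intermediate
12 | trimethylsilyl ketene acetal of 11 | C=C(O[Si](C)(C)C)O[C@H](c1ccco1)/C=C(\C)[C@H](C)CO[Si](C)(C)C(C)(C)C | intermediate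
13 | trimethylsilyl ester of 14 | C[Si](C)(C)OC(=O)C[C@@](C)([C@H](C)CO[Si](C)(C)C(C)(C)C)/C=C/c1ccco1 | intermediate
14 | (3R,4E)-3-{(2S)-1-[(tert-butyldimethylsilyl)oxy]propan-2-yl}-5-(furan-2-yl)-3-methylpent-4-enoic acid | OC(=O)C[C@@](C)([C@H](C)CO[Si](C)(C)C(C)(C)C)/C=C/c1ccco1 | intermediate
15 | tert-butyl ester of 14 | CC(C)(C)OC(=O)C[C@@](C)([C@H](C)CO[Si](C)(C)C(C)(C)C)/C=C/c1ccco1 | intermediate
16 | tert-butyl (3R,4E)-5-(furan-2-yl)-3-[(2S)-1-hydroxypropan-2-yl]-3-methylpent-4-enoate | CC(C)(C)OC(=O)C[C@@](C)([C@H](C)CO)/C=C/c1ccco1 | intermediate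
17 | tert-butyl (3R,4E)-5-(furan-2-yl)-3-methyl-3-[(2S)-1-oxopropan-2-yl]pent-4-enoate | CC(C)(C)OC(=O)C[C@@](C)([C@H](C)C=O)/C=C/c1ccco1 | intermediate
18 | (2S,3R,4E)-3-(2-tert-butoxy-2-oxoethyl)-5-(furan-2-yl)-2,3-dimethylpent-4-enoic acid | CC(C)(C)OC(=O)C[C@@](C)([C@H](C)C(=O)O)/C=C/c1ccco1 | intermediate
19 | ethyl propanoate | CCC(=O)OCC | starting material
20 | di-tert-butyl oxalate | CC(C)(C)OC(=O)C(=O)OC(C)(C)C | starting material
21 | lithium enolate of ethyl propanoate | CC=C(OCC)O[Li] | intermediate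
22 | 1-tert-butyl 4-ethyl 3-methyl-2-oxobutanedioate | CCOC(=O)C(C)C(=O)C(=O)OC(C)(C)C | intermediate
23 | 1-tert-butyl 4-ethyl (2Z)-3-methyl-2-{[(trifluoromethyl)sulfonyl]oxy}but-2-enedioate | CCOC(=O)/C(C)=C(\OS(=O)(=O)C(F)(F)F)C(=O)OC(C)(C)C | intermediate
24 | (E)-2-(2-ethoxyethenyl)-4,4,5,5-tetramethyl-1,3,2-dioxaborolane | CCO/C=C/B1OC(C)(C)C(C)(C)O1 | starting material
25 | 1-tert-butyl 4-ethyl (2E)-2-[(E)-2-ethoxyethenyl]-3-methylbut-2-enedioate | CCOC(=O)/C(C)=C(\C=C\OCC)C(=O)OC(C)(C)C | intermediate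
26 | 1-tert-butyl 4-ethyl (2E)-3-methyl-2-(2-oxoethyl)but-2-enedioate | CCOC(=O)/C(C)=C(\CC=O)C(=O)OC(C)(C)C | intermediate
27 | tert-butyl 3-methyl-2-oxo-2H-pyran-4-carboxylate | CC1=C(C(=O)OC(C)(C)C)C=COC1=O | intermediate
28 | tert-butyl 3-(bromomethyl)-2-oxo-2H-pyran-4-carboxylate | BrCC1=C(C(=O)OC(C)(C)C)C=COC1=O | intermediate
29 | acid chloride of 18 | CC(C)(C)OC(=O)C[C@@](C)([C@H](C)C(=O)Cl)/C=C/c1ccco1 | intermediate
30 | {[4-(tert-butoxycarbonyl)-2-oxo-2H-pyran-3-yl]methyl}zinc bromide | Br[Zn]CC1=C(C(=O)OC(C)(C)C)C=COC1=O | intermediate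
31 | tert-butyl 3-[(3S,4R,5E)-4-(2-tert-butoxy-2-oxoethyl)-6-(furan-2-yl)-3,4-dimethyl-2-oxohex-5-en-1-yl]-2-oxo-2H-pyran-4-carboxylate | CC(C)(C)OC(=O)C1=C(CC(=O)[C@@H](C)[C@](C)(CC(=O)OC(C)(C)C)/C=C/c2ccco2)C(=O)OC=C1 | intermediate
32 | bridged-lactone cycloadduct: C19(=O)–O–C2 bridge (α), C3=C4, 4-CO2t-Bu, 7-oxo, 1β-(furan-2-yl), 10β-H, 8α-Me, 9α-Me, 9β-CH2CO2t-Bu | O=C1C[C@@]23C(=O)O[C@@H](C=C2C(=O)OC(C)(C)C)[C@@H](c4ccco4)[C@@H]3[C@@](C)(CC(=O)OC(C)(C)C)[C@@H]1C | intermediate
33 | cycloadduct diacid (4-CO2H, 9β-CH2CO2H) | O=C1C[C@@]23C(=O)O[C@@H](C=C2C(=O)O)[C@@H](c4ccco4)[C@@H]3[C@@](C)(CC(=O)O)[C@@H]1C | intermediate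
34 | dilithium dicarboxylate of 33 | [Li+].[Li+].O=C1C[C@@]23C(=O)O[C@@H](C=C2C([O-])=O)[C@@H](c4ccco4)[C@@H]3[C@@](C)(CC([O-])=O)[C@@H]1C | intermediate
35 | 2α,7α,19-trihydroxy diacid (bridge opened, ring E not yet closed) | O[C@@H]1C[C@@]2(CO)C(C(=O)O)=C[C@H](O)[C@@H](c4ccco4)[C@@H]2[C@@](C)(CC(=O)O)[C@@H]1C | intermediate
36 | 2α,7α-dihydroxy 18,19-olide acid (C3=C4, 1β-furan-2-yl, 9β-CH2CO2H) | O[C@@H]1C[C@@]23COC(=O)C2=C[C@H](O)[C@@H](c4ccco4)[C@@H]3[C@@](C)(CC(=O)O)[C@@H]1C | intermediate
37 | 2-O-TBS ether, TBS ester of 36 | O[C@@H]1C[C@@]23COC(=O)C2=C[C@H](O[Si](C)(C)C(C)(C)C)[C@@H](c4ccco4)[C@@H]3[C@@](C)(CC(=O)O[Si](C)(C)C(C)(C)C)[C@@H]1C | intermediate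
38 | 2α-(tert-butyldimethylsilyloxy)-7α-hydroxy 18,19-olide acid | O[C@@H]1C[C@@]23COC(=O)C2=C[C@H](O[Si](C)(C)C(C)(C)C)[C@@H](c4ccco4)[C@@H]3[C@@](C)(CC(=O)O)[C@@H]1C | intermediate
39 | mixed acetic anhydride of 40 | CC(=O)O[C@@H]1C[C@@]23COC(=O)C2=C[C@H](O[Si](C)(C)C(C)(C)C)[C@@H](c4ccco4)[C@@H]3[C@@](C)(CC(=O)OC(C)=O)[C@@H]1C | intermediate
40 | 7α-acetoxy-2α-(tert-butyldimethylsilyloxy) 18,19-olide acid | CC(=O)O[C@@H]1C[C@@]23COC(=O)C2=C[C@H](O[Si](C)(C)C(C)(C)C)[C@@H](c4ccco4)[C@@H]3[C@@](C)(CC(=O)O)[C@@H]1C | intermediate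
41 | acid chloride of 40 | CC(=O)O[C@@H]1C[C@@]23COC(=O)C2=C[C@H](O[Si](C)(C)C(C)(C)C)[C@@H](c4ccco4)[C@@H]3[C@@](C)(CC(=O)Cl)[C@@H]1C | intermediate
42 | 2-O-tert-butyldimethylsilyl ether of the target (ring C closed, 12-oxo) | CC(=O)O[C@@H]1C[C@@]23COC(=O)C2=C[C@H](O[Si](C)(C)C(C)(C)C)[C@H]2c4occc4C(=O)C[C@@](C)([C@@H]1C)[C@@H]23 | intermediate
43 | CNP0182929.1: 7α-acetoxy-2α-hydroxy-12-oxo 1,16-cyclo-neo-clerod-3-ene 18,19-olide with furan ring D fused to ring C | CC(=O)O[C@@H]1C[C@@]23COC(=O)C2=C[C@H](O)[C@H]2c4occc4C(=O)C[C@@](C)([C@@H]1C)[C@@H]23 | target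

## Step count and risks

Total step count: 23. Longest linear sequence: 18 steps (steps 1–10, then 16–23); steps 11–15 build the pyrone fragment in parallel.

**Step 17 (cycloaddition).** What may go wrong: insufficient endo-furyl/exo-tether or π-facial discrimination, partial loss of the E-geometry through a stepwise zwitterionic addition, or CO2 extrusion if a higher temperature is needed. Fallback (sets out from 27, comes back at 32): the diene is activated with a removable bromine. Bromination of 27 at the ring CH next to the ester (Br2, CH2Cl2, 0 °C; then Et3N) should give the 5-bromopyrone F1. NBS/AIBN then gives the bromomethyl compound F2, and zinc insertion gives the zinc reagent F3. Acylation of F3 by 29 as in step 16 gives the bromopyrone ketone F4. Bromo-2-pyrones are more reactive, ambiphilic dienes with a stronger endo preference, so cycloaddition at 60–70 °C should give the C3-bromo adduct F5. Bu3SnH/AIBN (PhH, 80 °C) removes the vinylic bromine and the route is rejoined at 32.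

**Step 16 (fragment coupling).** What may go wrong: acylation of the ambident zinc reagent at the ring carbon, O-acylation or pyrone opening by the enol of the new ketone, and epimerisation at C8 through a ketene. Fallback (sets out from 16, comes back at 31): carbonyl addition followed by oxidation instead of acylation. Dess–Martin oxidation of 16 gives aldehyde 17, isolated this time. CrCl2 (THF, rt) converts 28 into the benzylic-type organochromium reagent F6 of trivalent chromium. Its Nozaki–Hiyama addition to 17 gives the secondary alcohols F7 (both C7 epimers) through non-nucleophilic chromium alkoxides that should not open the pyrone. Dess–Martin oxidation of F7 rejoins the route at 31.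

**Step 22 (ring C closure).** What may go wrong: intermolecular acylation at the free furan α-position (C15) and Lewis-acid-induced furan decomposition outrunning closure of the seven-membered ring. Fallback (sets out from 40, comes back at 42): the α-position is blocked first. NBS (DMF, 0 °C) should brominate C15 of 40 to give the bromofuran acid F8. The same chloroenamine gives its acid chloride F9, and SnCl4 cyclises it to the bromo ketone F10, with only C13 left for attack. Pd(PPh3)4/Bu3SnH (PhMe, 60 °C) then reduces the furyl bromide and the route is rejoined at 42.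

Further compounds
F1 | step 17 | tert-butyl 5-bromo-3-methyl-2-oxo-2H-pyran-4-carboxylate | CC1=C(C(=O)OC(C)(C)C)C(Br)=COC1=O
F2 | step 17 | tert-butyl 5-bromo-3-(bromomethyl)-2-oxo-2H-pyran-4-carboxylate | BrCC1=C(C(=O)OC(C)(C)C)C(Br)=COC1=O
F3 | step 17 | {[5-bromo-4-(tert-butoxycarbonyl)-2-oxo-2H-pyran-3-yl]methyl}zinc bromide | Br[Zn]CC1=C(C(=O)OC(C)(C)C)C(Br)=COC1=O
F4 | step 17 | 5-bromo analogue of 31 | CC(C)(C)OC(=O)C1=C(CC(=O)[C@@H](C)[C@](C)(CC(=O)OC(C)(C)C)/C=C/c2ccco2)C(=O)OC=C1Br
F5 | step 17 | C3-bromo analogue of cycloadduct 32 | O=C1C[C@@]23C(=O)O[C@@H](C(Br)=C2C(=O)OC(C)(C)C)[C@@H](c4ccco4)[C@@H]3[C@@](C)(CC(=O)OC(C)(C)C)[C@@H]1C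
F6 | step 16 | dichloro{[4-(tert-butoxycarbonyl)-2-oxo-2H-pyran-3-yl]methyl}chromium | Cl[Cr](Cl)CC1=C(C(=O)OC(C)(C)C)C=COC1=O
F7 | step 16 | C7 alcohols corresponding to 31 (both epimers) | CC(C)(C)OC(=O)C1=C(CC(O)[C@@H](C)[C@](C)(CC(=O)OC(C)(C)C)/C=C/c2ccco2)C(=O)OC=C1
F8 | step 22 | 15-bromo analogue of 40 (5-bromofuran-2-yl) | CC(=O)O[C@@H]1C[C@@]23COC(=O)C2=C[C@H](O[Si](C)(C)C(C)(C)C)[C@@H](c4ccc(Br)o4)[C@@H]3[C@@](C)(CC(=O)O)[C@@H]1C
F9 | step 22 | acid chloride of F8 | CC(=O)O[C@@H]1C[C@@]23COC(=O)C2=C[C@H](O[Si](C)(C)C(C)(C)C)[C@@H](c4ccc(Br)o4)[C@@H]3[C@@](C)(CC(=O)Cl)[C@@H]1C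
F10 | step 22 | 15-bromo analogue of 42 | CC(=O)O[C@@H]1C[C@@]23COC(=O)C2=C[C@H](O[Si](C)(C)C(C)(C)C)[C@H]2c4oc(Br)cc4C(=O)C[C@@](C)([C@@H]1C)[C@@H]23
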